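## The problem

Target **19** is (2S)-2-(3,4-dimethoxyphenyl)-8-hydroxy-5,6,7-trimethoxychroman-4-one: a benzo-fused dihydropyranone (rings A and C) that carries ring B on C2 through one C–C bond. C2 is the only stereocentre, so nothing in the molecule can relay chirality to it and it has to be set by a catalyst. C2 is also the β-carbon of an aryloxy ketone, and base or hot acid opens ring C by retro-oxa-Michael reaction to an achiral 2'-hydroxychalcone; every operation after C2 is set must therefore be neutral or buffered. Ring A is hexasubstituted and carries five contiguous oxygens that must be told apart: three methyl ethers, the ring oxygen O1 and the free hydroxyl on C8. The 5-methoxy group lies peri to the C4 carbonyl and is cleaved by chelating Lewis acids, and the 8-hydroxy/5-methoxy pair is a hydroquinone monoether that oxidants turn into a quinone. The C8 oxygen therefore needs a mask that survives an oxidant and comes off last under neutral, non-oxidising conditions that spare the hydrogenolysable benzylic C2–O1 bond. The enabling feature is ring B: C3' and C4' carry vicinal methoxy groups and C2', C5' and C6' carry hydrogen, so C2'–C3'–C4'–C5' is the skeleton of a symmetric 2,3-dimethoxybutadiene and C1'–C6' is an ethynyl group on C2. A C2 that bears an alkyne is in turn the product of a conjugate alkynylation of a chromone, a reaction with a catalytic asymmetric version.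

## Retrosynthesis

**19 ⇒ 18.** The O–H bond on C8 is traced back to a benzyl ether. Benzyl is chosen over a fourth methyl or a silyl group because it is distinguishable from the three methoxy groups, survives silyl triflate, fluoride, low-valent cobalt and a quinone oxidant, and leaves by hydrogenolysis without acid or base. The forward step must stop before the benzylic C2–O1 bond or the ketone is reduced.

**18 ⇒ 17.** The 3,4-dimethoxyphenyl ring is taken back to its 2',5'-dihydro form, the 1,4-cyclohexadiene **17**. This adds only two hydrogens but exposes the ring as a cycloadduct. The forward step is a dehydrogenation that must be faster than oxidation of the chromanone C2–C3 bond.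

**17 ⇒ 13 + 16.** The C1'–C2' and C5'–C6' bonds are cut, which removes ring B entirely and leaves the ethynylchromanone **13** and diene **16**. The neighbouring options are weaker: a [2+2+2] assembly from three alkynes would need methoxyalkynes and has no regiocontrol, and reversing the roles (diene on C2, dioxygenated dienophile) has no practical two-carbon partner. Here the diene is symmetric, so only one constitution can form. The forward reaction must engage an unactivated terminal alkyne under neutral conditions, which a thermal Diels–Alder reaction cannot do and a low-valent cobalt catalyst can.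

**16 ⇒ 14.** The two enol ether C–O bonds of **16** go back to the carbonyl groups of butane-2,3-dione **14** by way of the bis-ketal **15**. This is a single known operation from a bulk chemical.

**13 ⇒ 12 ⇒ 8 + 9.** The terminal C–H of **13** comes from the silylalkyne **12**, and the C2–C(sp) bond of **12** is cut to give chromone **8** and trimethylsilylacetylene **9**. This is the stereo-defining disconnection: a flat, achiral heteroaromatic ketone replaces the stereocentre. The forward reaction must add an acetylide to C2 of a weakly electrophilic vinylogous ester with face control. That calls for activation of **8** as the benzopyrylium salt **10** and a chiral copper acetylide, with the chromanone released from the silyl enol ether **11**.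

**8 ⇒ 6.** The O1–C2 and C2–C3 bonds are cut, so C2 becomes a one-carbon unit delivered by a formamide acetal to the methyl ketone **6** via enaminone **7**. The precursor is a plain acetophenone, and the forward step is the standard enaminone route to 2,3-unsubstituted chromones.

**6 ⇒ 5 ⇒ 4.** The benzyl group is removed to give the dihydroxyacetophenone **5**, and the aryl–acyl bond is cut to give catechol **4**. In **5** the two hydroxyls differ electronically: one is chelated to the acetyl group and the other is not. That difference allows selective benzylation without protecting-group traffic. In **4** only one ring position is free, so acylation has no regiochemical choice.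

**4 ⇒ 2 ⇒ 1.** The second catechol oxygen is traced to a formyl group (aldehyde **2**, via formate **3**) and the formyl group to a C–H of 3,4,5-trimethoxyphenol **1**. Phenol **1** is symmetric, so the first ortho-functionalisation is unambiguous. It is a commercial compound that already holds four of the five ring A oxygens.

## Roads not taken

**Alternative 1:** Ring A is built last by cutting C8–C8a and tracing C5–C8 to a squaric ester unit. The forward key step heats the cyclobutenone **A2**; it opens to a dienylketene, the ketene carbon closes onto the enol ether carbon of the dihydropyran in a six-electron electrocyclisation, and tautomerisation gives phenol **A1**.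
- Merits: all five ring A oxygens arrive regiospecifically and the C8 hydroxyl is the only free one, so the differentiation problem disappears. In this respect it is better than the chosen plan, which spends five classical steps on ring A.
- Weak points: **A2** needs an enantioenriched, metallated 2-aryl-4-silyloxydihydropyran and a 1,2-addition and O-methylation on a squaric diester, which is a long preamble. **A1** still has to be desilylated and oxidised at C4 while the free C8 hydroxyl sits para to the 5-methoxy group, the most oxidisable position in the molecule, so a protecting group returns.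
- Comparison: the chosen plan sets against this a commercial ring A, a C4 carbonyl that is present from the chromone stage, and a shorter sequence.

**Alternative 2:** The C4a–C4, C4–C3 and O1–C2 bonds are cut. In the forward step the iodophenol **A4**, carbon monoxide and the arylalkyne **A5** undergo a palladium-catalysed carbonylative coupling in a secondary amine, and the resulting ynone closes 6-endo to the flavone **A3**.
- Merits: the whole carbon skeleton is assembled convergently in one very well-precedented step, and ring B comes from a cheap alkyne. On precedent and step count to the skeleton it is stronger than the chosen plan.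
- Weak points: **A3** is flat, so the C2 stereocentre must come afterwards from an enantioselective reduction of the C2=C3 bond of an electron-rich flavone to reach **18**. That transformation is much less general than nucleophilic additions to chromones and competes with reduction of the C4 ketone. **A4** also needs the same differentiated catechol plus a regioselective iodination, and 5-exo closure to an aurone is a known competitor.
- Comparison: the chosen plan sets against this a stereocentre created in the C–C bond-forming event itself and no hydride step next to a reducible ketone.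

**Alternative 3:** The O1–C2 and C3–C4 bonds are cut. In the forward step a chiral BINOL-derived phosphoric acid dehydrates the hydroxybenzyl alcohol **A7** to an ortho-quinone methide, which adds the styrene **A8** to give the flavan **A6**.
- Merits: ring C and the stereocentre form in one catalytic step from two simple, electronically matched partners, which is better step economy at the ring-forming stage than the chosen plan.
- Weak points: **A6** has a methylene at C4. Reaching **18** needs a benzylic oxidation in a molecule whose C2–H (benzylic and α to oxygen) and benzyl ether CH2 are at least as activated. The quinone methide has no substituent on the methide carbon, oligomerises readily, and offers the catalyst little to hold. **A7** again presupposes the differentiated catechol.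
- Comparison: the chosen plan never needs a C–H oxidation because the ketone is present from the start.

Key step: step 9

Assumption: the sense of induction of the CuI/StackPhos alkynylation is taken from simpler chromones; the ligand antipode that leads to the 2S series is the one specified, and the configuration of **12** is to be confirmed before the material is carried on.

## Route

Step 1
Reactants: 1 3,4,5-trimethoxyphenol
Product: 2 6-hydroxy-2,3,4-trimethoxybenzaldehyde
Conditions: MgCl2, Et3N, paraformaldehyde, MeCN, reflux; then 1 M HCl
Reagents that add atoms: paraformaldehyde (as formaldehyde), C=O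
Why: Casnati–Skattebøl ortho-formylation: the magnesium phenoxide delivers formaldehyde to the ortho carbon through a six-membered chelate and a second equivalent of formaldehyde oxidises the benzylic alkoxide by hydride transfer; the two ortho positions of 1 are equivalent, so one aldehyde is expected.

Step 2
Reactants: 2 6-hydroxy-2,3,4-trimethoxybenzaldehyde
Product: 4 3,4,5-trimethoxybenzene-1,2-diol, via aryl formate 3 (not isolated)
Conditions: 30% H2O2, H3BO3, cat. H2SO4, THF, rt, argon
Reagents that add atoms: hydrogen peroxide, OO
Why: Dakin oxidation: the hydroperoxide adduct of the aldehyde rearranges with migration of the electron-rich aryl group to oxygen (Baeyer–Villiger type) and formate 3 hydrolyses in the aqueous acid; the acidic boric acid medium should keep the oxidation-prone catechol from reacting further, and 4 is used crude.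

Step 3
Reactants: 4 3,4,5-trimethoxybenzene-1,2-diol
Product: 5 1-(2,3-dihydroxy-4,5,6-trimethoxyphenyl)ethan-1-one
Conditions: AcOH, BF3·OEt2, 80 °C, argon; then aq. NaOAc
Reagents that add atoms: acetic acid, CC(=O)O
Why: Friedel–Crafts (Nencki-type) C-acylation of a polyoxygenated arene; the single free ring position is ortho to a hydroxyl and a methoxy group and para to another methoxy group, and BF3 in acetic acid acylates phenols of this type without cleaving aryl methyl ethers.

Step 4
Reactants: 5 1-(2,3-dihydroxy-4,5,6-trimethoxyphenyl)ethan-1-one
Product: 6 1-[3-(benzyloxy)-2-hydroxy-4,5,6-trimethoxyphenyl]ethan-1-one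
Conditions: NaH (2.1 equiv), DMSO–THF, rt; BnBr (1.0 equiv); then 1 M HCl
Reagents that add atoms: benzyl bromide, BrCc1ccccc1
Why: Williamson etherification of a catechol dianion: in the disodium salt the oxide ortho to the acetyl group is chelated and conjugated to the carbonyl, so the other oxide is the stronger nucleophile and should take the single equivalent of benzyl bromide.

Step 5
Reactants: 6 1-[3-(benzyloxy)-2-hydroxy-4,5,6-trimethoxyphenyl]ethan-1-one
Product: 8 8-(benzyloxy)-5,6,7-trimethoxy-4H-chromen-4-one, via enaminone 7 (not isolated)
Conditions: Me2NCH(OMe)2, toluene, 100 °C; concentrate; then conc. HCl, CH2Cl2, rt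
Reagents that add atoms: N,N-dimethylformamide dimethyl acetal, COC(OC)N(C)C
Why: Enaminone route to chromones: the amide acetal condenses with the acetyl methyl group to give 7, and acid then promotes conjugate addition of the phenol and loss of dimethylamine (addition–elimination), closing the pyranone; the benzyl ether and methyl ethers are inert to both stages.

Step 6
Reactants: 8 8-(benzyloxy)-5,6,7-trimethoxy-4H-chromen-4-one; 9 trimethylsilylacetylene
Product: 12 (2S)-8-(benzyloxy)-5,6,7-trimethoxy-2-[(trimethylsilyl)ethynyl]chroman-4-one, via 4-silyloxybenzopyrylium triflate 10 (not isolated), via silyl enol ether 11 (not isolated)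
Conditions: TBSOTf (1.3 equiv), CH2Cl2, rt; then 9, CuI (10 mol %), StackPhos (12 mol %, antipode giving 2S), i-Pr2NEt, toluene, −78 to −40 °C; then 1 M HCl, THF, 0 °C
Reagents that add atoms: none
Why: Copper-catalysed enantioselective alkynylation of chromones through 4-silyloxybenzopyrylium ions: the silyl triflate converts 8 into the electrophilic salt 10, the monovalent copper acetylide generated from 9, CuI and the amine adds to C2 inside the pocket of the axially chiral P,N ligand, which selects the face that leads to 2S, and dilute acid hydrolyses silyl enol ether 11 without opening ring C.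

Step 7
Reactants: 12 (2S)-8-(benzyloxy)-5,6,7-trimethoxy-2-[(trimethylsilyl)ethynyl]chroman-4-one
Product: 13 (2S)-8-(benzyloxy)-2-ethynyl-5,6,7-trimethoxychroman-4-one
Conditions: TBAF (1.1 equiv), AcOH (1.5 equiv), THF, −20 to 0 °C
Reagents that add atoms: none
Why: Fluoride-induced cleavage of the alkynyl C–Si bond; acetic acid buffers the fluoride so that no C3 enolate forms, since an enolate would expel the phenoxide (retro-oxa-Michael) and racemise C2.

Step 8
Reactants: 14 butane-2,3-dione
Product: 16 2,3-dimethoxybuta-1,3-diene, via 2,2,3,3-tetramethoxybutane 15 (not isolated)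
Conditions: HC(OMe)3, MeOH, cat. H2SO4, reflux; then NH4H2PO4, slow distillation (bath ca. 150 °C)
Reagents that add atoms: trimethyl orthoformate, COC(OC)OC; methanol, CO
Why: Acid-catalysed ketalisation with the orthoformate as water scavenger gives bis-ketal 15, which loses two molecules of methanol on heating with the weakly acidic ammonium salt (elimination to the bis-enol ether) while the volatile diene distils out; this is the established preparation of this diene.

Step 9
Reactants: 13 (2S)-8-(benzyloxy)-2-ethynyl-5,6,7-trimethoxychroman-4-one; 16 2,3-dimethoxybuta-1,3-diene
Product: 17 (2S)-8-(benzyloxy)-2-(4,5-dimethoxycyclohexa-1,4-dien-1-yl)-5,6,7-trimethoxychroman-4-one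
Conditions: CoBr2(dppe) (10 mol %), Zn powder (20 mol %), ZnI2 (20 mol %), CH2Cl2, rt, 16 in threefold excess, slow addition of 13; filtration through basic alumina
Reagents that add atoms: none
Why: Zinc reduces the divalent cobalt precatalyst to a monovalent cobalt species and ZnI2 removes halide, giving a cationic centre that binds the s-cis diene and the alkyne, couples them oxidatively to a trivalent cobaltacycle and reductively eliminates the 1,4-cyclohexadiene. The closest known reaction type is the cobalt-catalysed neutral [4+2] cycloaddition of unactivated terminal alkynes with 2,3-dimethylbutadiene and 2-silyloxybutadiene. The six-membered carbocycle that becomes ring B is closed by intermolecular [4+2] annulation, which forms C1'–C2' and C5'–C6' in one catalytic cycle. No stereocentre is created; C2 was set in step 6, none of its bonds is touched and the medium contains neither base nor protic acid, so its configuration should be retained. The step needs chemoselectivity for the cross-cycloaddition over alkyne cyclotrimerisation and diene dimerisation, which the chelating diphosphine, the threefold excess of 16 and slow addition of 13 should provide. No regiochemical question arises because 16 is symmetric. The ketone, the aryl ethers and the benzyl ether are spectators. Product 17 is an acid-sensitive enediol diether and is taken on after filtration through basic alumina, not silica.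

Step 10
Reactants: 17 (2S)-8-(benzyloxy)-2-(4,5-dimethoxycyclohexa-1,4-dien-1-yl)-5,6,7-trimethoxychroman-4-one
Product: 18 (2S)-8-(benzyloxy)-2-(3,4-dimethoxyphenyl)-5,6,7-trimethoxychroman-4-one
Conditions: DDQ (1.05 equiv), toluene, 0 °C
Reagents that add atoms: none
Why: Quinone dehydrogenation of a 1,4-cyclohexadiene: hydride abstraction from a doubly allylic methylene gives a methoxy-stabilised cyclohexadienyl cation that loses a proton to the arene; this is much faster than dehydrogenation of the chromanone C2–C3 bond, so one equivalent at 0 °C should leave ring C and the benzyl ether intact.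

Step 11
Reactants: 18 (2S)-8-(benzyloxy)-2-(3,4-dimethoxyphenyl)-5,6,7-trimethoxychroman-4-one
Product: 19 (2S)-2-(3,4-dimethoxyphenyl)-8-hydroxy-5,6,7-trimethoxychroman-4-one
Conditions: H2 (1 atm), 10% Pd/C, EtOAc, rt, stopped at one equivalent of uptake
Reagents that add atoms: none
Why: Hydrogenolysis of an aryl benzyl ether over palladium on carbon; the medium is neutral, so C2 and the peri methoxy group are not at risk, and the O-benzyl bond cleaves faster than the benzylic C2–O1 bond or the aryl ketone is reduced.

## Compound list

1 | 3,4,5-trimethoxyphenol | COc1cc(O)cc(OC)c1OC | starting material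
2 | 6-hydroxy-2,3,4-trimethoxybenzaldehyde | COc1cc(O)c(C=O)c(OC)c1OC | intermediate
3 | 6-hydroxy-2,3,4-trimethoxyphenyl formate | COc1cc(O)c(OC=O)c(OC)c1OC | intermediate
4 | 3,4,5-trimethoxybenzene-1,2-diol | COc1cc(O)c(O)c(OC)c1OC | intermediate
5 | 1-(2,3-dihydroxy-4,5,6-trimethoxyphenyl)ethan-1-one | CC(=O)c1c(O)c(O)c(OC)c(OC)c1OC | intermediate
6 | 1-[3-(benzyloxy)-2-hydroxy-4,5,6-trimethoxyphenyl]ethan-1-one | CC(=O)c1c(O)c(OCc2ccccc2)c(OC)c(OC)c1OC | intermediate
7 | (E)-1-[3-(benzyloxy)-2-hydroxy-4,5,6-trimethoxyphenyl]-3-(dimethylamino)prop-2-en-1-one | CN(C)/C=C/C(=O)c1c(O)c(OCc2ccccc2)c(OC)c(OC)c1OC | intermediate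
8 | 8-(benzyloxy)-5,6,7-trimethoxy-4H-chromen-4-one | O=c1ccoc2c(OCc3ccccc3)c(OC)c(OC)c(OC)c12 | intermediate
9 | trimethylsilylacetylene | C#C[Si](C)(C)C | starting material
10 | 8-(benzyloxy)-4-(tert-butyldimethylsilyloxy)-5,6,7-trimethoxychromenylium trifluoromethanesulfonate | CC(C)(C)[Si](C)(C)Oc1cc[o+]c2c(OCc3ccccc3)c(OC)c(OC)c(OC)c12.[O-]S(=O)(=O)C(F)(F)F | intermediate
11 | (2S)-8-(benzyloxy)-4-(tert-butyldimethylsilyloxy)-5,6,7-trimethoxy-2-[(trimethylsilyl)ethynyl]-2H-chromene | C[Si](C)(C)C#C[C@@H]1C=C(O[Si](C)(C)C(C)(C)C)c2c(c(OCc3ccccc3)c(OC)c(OC)c2OC)O1 | intermediate
12 | (2S)-8-(benzyloxy)-5,6,7-trimethoxy-2-[(trimethylsilyl)ethynyl]chroman-4-one | C[Si](C)(C)C#C[C@@H]1CC(=O)c2c(c(OCc3ccccc3)c(OC)c(OC)c2OC)O1 | intermediate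
13 | (2S)-8-(benzyloxy)-2-ethynyl-5,6,7-trimethoxychroman-4-one | C#C[C@@H]1CC(=O)c2c(c(OCc3ccccc3)c(OC)c(OC)c2OC)O1 | intermediate
14 | butane-2,3-dione | CC(=O)C(C)=O | starting material
15 | 2,2,3,3-tetramethoxybutane | COC(C)(OC)C(C)(OC)OC | intermediate
16 | 2,3-dimethoxybuta-1,3-diene | C=C(OC)C(=C)OC | intermediate
17 | (2S)-8-(benzyloxy)-2-(4,5-dimethoxycyclohexa-1,4-dien-1-yl)-5,6,7-trimethoxychroman-4-one | COC1=C(OC)CC([C@@H]2CC(=O)c3c(c(OCc4ccccc4)c(OC)c(OC)c3OC)O2)=CC1 | intermediate
18 | (2S)-8-(benzyloxy)-2-(3,4-dimethoxyphenyl)-5,6,7-trimethoxychroman-4-one | COc1ccc([C@@H]2CC(=O)c3c(c(OCc4ccccc4)c(OC)c(OC)c3OC)O2)cc1OC | intermediate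
19 | (2S)-2-(3,4-dimethoxyphenyl)-8-hydroxy-5,6,7-trimethoxychroman-4-one | COc1ccc([C@@H]2CC(=O)c3c(c(O)c(OC)c(OC)c3OC)O2)cc1OC | target

## Step count and risks

Total: 11 steps. Longest linear sequence: 10 steps (steps 1–7 and 9–11 from 1); step 8 is a one-step side branch.

**Step 9 (key step).** The Lewis-acidic ZnI2 may degrade or polymerise the electron-rich diene before the cobalt cycle takes it up, the alkyne may trimerise when diene concentration falls, and chelation of the catalyst by the keto-ether substrate may stall turnover. The enediol diether product may also hydrolyse during isolation. Fallback: ring B is introduced intact. Starting from chromone 8, a palladium-catalysed asymmetric conjugate addition of (3,4-dimethoxyphenyl)boronic acid is used, with Pd(OCOCF3)2, the t-BuPyOx antipode that gives the 2S series, NH4PF6 and water in 1,2-dichloroethane at 60 °C. This is a known reaction of chromones and gives 18 directly, where the route is rejoined. No compound outside the list is made (F0).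

**Step 6.** The benzopyrylium ion carries four donor oxygens and a peri methoxy group next to the silyloxy group, so acetylide addition may be slow. Slow catalysed addition allows an unligated background reaction to erode enantioselectivity, and the sense of induction is assumed by analogy. Fallback: the stereocentre is obtained by resolution instead of asymmetric C–C bond formation. Starting from 8, the same silyl triflate activation and CuI with i-Pr2NEt but no chiral ligand, at 0 °C to rt, should give racemic 8-(benzyloxy)-4-(tert-butyldimethylsilyloxy)-5,6,7-trimethoxy-2-[(trimethylsilyl)ethynyl]-2H-chromene F1. Acid hydrolysis gives racemic 8-(benzyloxy)-5,6,7-trimethoxy-2-[(trimethylsilyl)ethynyl]chroman-4-one F2. Kinetic resolution by asymmetric transfer hydrogenation follows, with RuCl(p-cymene)(TsDPEN) in the antipode that reduces the 2R ketone faster and HCO2H/Et3N; this is a known resolution of 2-substituted chroman-4-ones. It should convert the unwanted enantiomer into (2R,4R)-8-(benzyloxy)-5,6,7-trimethoxy-2-[(trimethylsilyl)ethynyl]chroman-4-ol F3 and leave 12, which is separated by chromatography and rejoins the route.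

**Step 4.** Differentiation of the two oxides may be incomplete, giving alkylation at the chelated oxygen or on both oxygens. Fallback: selective dealkylation replaces selective alkylation. Starting from 5, excess BnBr and K2CO3 in DMF at 60 °C should give 1-[2,3-bis(benzyloxy)-4,5,6-trimethoxyphenyl]ethan-1-one F4. MgBr2·OEt2 in toluene–ether at reflux then cleaves only the benzyl ether ortho to the carbonyl through a magnesium chelate, a known selective debenzylation that spares methyl ethers, and returns 6.

**Step 7.** Fluoride that is not fully buffered may enolise C3 and open ring C, with loss of enantiopurity on re-closure. Fallback: the silicon is carried through the cycloaddition and removed from sp2 carbon under acid.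
- Starting from 12, the conditions of step 9 with 16 (silylalkynes are competent partners) should give (2S)-8-(benzyloxy)-2-[4,5-dimethoxy-2-(trimethylsilyl)cyclohexa-1,4-dien-1-yl]-5,6,7-trimethoxychroman-4-one F5.
- DDQ as in step 10 gives (2S)-8-(benzyloxy)-2-[4,5-dimethoxy-2-(trimethylsilyl)phenyl]-5,6,7-trimethoxychroman-4-one F6.
- Protodesilylation with CF3CO2H in CH2Cl2 at 0 °C, an ipso-substitution activated by the para methoxy group, gives 18, where the route is rejoined.

## Further compounds

F0 | step 9 | none | none
F1 | step 6 | racemic 8-(benzyloxy)-4-(tert-butyldimethylsilyloxy)-5,6,7-trimethoxy-2-[(trimethylsilyl)ethynyl]-2H-chromene | C[Si](C)(C)C#CC1C=C(O[Si](C)(C)C(C)(C)C)c2c(c(OCc3ccccc3)c(OC)c(OC)c2OC)O1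
F2 | step 6 | racemic 8-(benzyloxy)-5,6,7-trimethoxy-2-[(trimethylsilyl)ethynyl]chroman-4-one | C[Si](C)(C)C#CC1CC(=O)c2c(c(OCc3ccccc3)c(OC)c(OC)c2OC)O1
F3 | step 6 | (2R,4R)-8-(benzyloxy)-5,6,7-trimethoxy-2-[(trimethylsilyl)ethynyl]chroman-4-ol | C[Si](C)(C)C#C[C@H]1C[C@@H](O)c2c(c(OCc3ccccc3)c(OC)c(OC)c2OC)O1
F4 | step 4 | 1-[2,3-bis(benzyloxy)-4,5,6-trimethoxyphenyl]ethan-1-one | CC(=O)c1c(OCc2ccccc2)c(OCc2ccccc2)c(OC)c(OC)c1OC
F5 | step 7 | (2S)-8-(benzyloxy)-2-[4,5-dimethoxy-2-(trimethylsilyl)cyclohexa-1,4-dien-1-yl]-5,6,7-trimethoxychroman-4-one | COC1=C(OC)CC([C@@H]2CC(=O)c3c(c(OCc4ccccc4)c(OC)c(OC)c3OC)O2)=C([Si](C)(C)C)C1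
F6 | step 7 | (2S)-8-(benzyloxy)-2-[4,5-dimethoxy-2-(trimethylsilyl)phenyl]-5,6,7-trimethoxychroman-4-one | COc1cc([C@@H]2CC(=O)c3c(c(OCc4ccccc4)c(OC)c(OC)c3OC)O2)c([Si](C)(C)C)cc1OC
A1 | alternative 1 | (2S,4S)-4-(tert-butyldimethylsilyloxy)-2-(3,4-dimethoxyphenyl)-5,6,7-trimethoxychroman-8-ol | COc1ccc([C@@H]2C[C@H](O[Si](C)(C)C(C)(C)C)c3c(c(O)c(OC)c(OC)c3OC)O2)cc1OC
A2 | alternative 1 | 4-[(2S,4S)-4-(tert-butyldimethylsilyloxy)-2-(3,4-dimethoxyphenyl)-3,4-dihydro-2H-pyran-5-yl]-2,3,4-trimethoxycyclobut-2-en-1-one (either configuration at the cyclobutenone carbon) | COc1ccc([C@@H]2C[C@H](O[Si](C)(C)C(C)(C)C)C(C3(OC)C(OC)=C(OC)C3=O)=CO2)cc1OC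
A3 | alternative 2 | 8-(benzyloxy)-2-(3,4-dimethoxyphenyl)-5,6,7-trimethoxy-4H-chromen-4-one | COc1ccc(-c2cc(=O)c3c(OC)c(OC)c(OC)c(OCc4ccccc4)c3o2)cc1OC
A4 | alternative 2 | 2-(benzyloxy)-6-iodo-3,4,5-trimethoxyphenol | COc1c(I)c(O)c(OCc2ccccc2)c(OC)c1OC
A5 | alternative 2 | 4-ethynyl-1,2-dimethoxybenzene | C#Cc1ccc(OC)c(OC)c1
A6 | alternative 3 | (2S)-8-(benzyloxy)-2-(3,4-dimethoxyphenyl)-5,6,7-trimethoxychromane | COc1ccc([C@@H]2CCc3c(c(OCc4ccccc4)c(OC)c(OC)c3OC)O2)cc1OC
A7 | alternative 3 | 2-(benzyloxy)-6-(hydroxymethyl)-3,4,5-trimethoxyphenol | OCc1c(O)c(OCc2ccccc2)c(OC)c(OC)c1OC
A8 | alternative 3 | 4-ethenyl-1,2-dimethoxybenzene | C=Cc1ccc(OC)c(OC)c1
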